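All runs are simulated on assumed constants; scatter was added.

| setting | red | teal | spring | midnight |
|---|---|---|---|---|
| starting material | 20 mM (fed, over 2.5 d) | 20 mM (fed, over 2.5 d) | 20 mM (fed, over 2.5 d) | 20 mM (fed, over 2.5 d) |
| capture agent | 4.3 mM | 16 mM | 5.00 mM | 20.0 mM |
| protic impurity | 0.40 mM | 0.40 mM | 0.400 mM | 0.400 mM |
| temperature | −5 °C | 6 °C |  |  |
| remark | run made earlier; the fed solution adds 0.50 times the starting volume | run made earlier; the fed solution adds 0.50 times the starting volume | at −10 °C throughout; the fed solution adds 0.50 times the starting volume | at −10 °C until 20 h, from then on at 10 °C; the fed solution adds 0.50 times the starting volume |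
| time |  |  | 2.5 d | 2.5 d |

- red (time / h: product / %, starting material / %): 2.50: 1.7, 2.5; 6.00: 5.2, 3.1; 12.0: 12.7, 4.1; 20.0: 24.3, 4.0; 25.0: 31.4, 3.8; 30.0: 38.5, 4.1; 40.0: 54.3, 3.8
- teal (time / h: product / %, starting material / %): 1.00: 1.0, 0.7; 2.50: 2.8, 0.5; 5.00: 6.2, 0.7; 10.0: 14.3, 0.7; 12.0: 17.2, 0.4; 15.0: 21.7, 0.1; 20.0: 29.4, 0.4

(standard deviation of a reading: 0.3 percentage points)

- charges are per starting volume, the dose included; the dosed solution carries all of it
- percentages count the whole charge, also what has not yet gone in
- a reading or a percentage of product counts all its forms, free or not
- a reading of starting material is of its free form alone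

1. the winner by amount of product, in percent of the starting material charged; "neither" if no more than 2 percentage points parts them (spring / midnight / neither)
2. how much product is there at the end, in percent of the starting material charged: spring
3. how much product is there at the end, in percent of the starting material charged: midnight

**The allowance.** If each protic impurity can destroy at most one starting material, you can bound that loss before reckoning a single rate. Charged impurity over charged starting material is 2.00%: this is the quench allowance, and red, teal, spring and midnight share it.

**The missing amount.** Now hold it against the readings. At 20.0 h red and teal have received the same feed, and feed minus product minus free starting material leaves 5.03% in red and 3.53% in teal. Both exceed the allowance, so the impurity cannot account for the whole gap. The gap is also smaller in warmer teal, though capture agent changed too. You may therefore read the excess as material on its way, not dead.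

**My reckoning.** At least 98.0% of midnight's charge escapes the quench, and its 40.0 h of warmth should release much of the excess. So I place midnight above 87%, while cold spring stays well under it.

**The forecast.** It names midnight as winner, with spring at 77% and midnight at 87%, on the ground “selectivity is about 0.87”. We part on midnight, because I count the excess as delayed.

**The flask.** The winner is midnight, with spring at 77.0% and midnight at 93.6%.

    intermediate B → intermediate C (k = 3.00 × 10⁻⁷ s⁻¹, Ea = 97.0 kJ mol⁻¹)
    starting material + product ⇌ idle adduct, settled at all times (K = 48.0 M⁻¹, ΔH = 2.00 kJ mol⁻¹)
    starting material + protic impurity → quenched substrate (k = 0.0260 M⁻¹ s⁻¹, Ea = 36.0 kJ mol⁻¹)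
    starting material → product (k = 4.70 × 10⁻⁵ s⁻¹, Ea = 95.0 kJ mol⁻¹)
    starting material → intermediate A (k = 5.30 × 10⁻⁶ s⁻¹, Ea = 97.0 kJ mol⁻¹)
    starting material → intermediate B (k = 6.10 × 10⁻⁷ s⁻¹, Ea = 102 kJ mol⁻¹)
    intermediate A → intermediate C (k = 6.60 × 10⁻⁶ s⁻¹, Ea = 87.0 kJ mol⁻¹)
    capture agent + intermediate C → trapped intermediate (k = 2.40 × 10⁻⁴ M⁻¹ s⁻¹, Ea = 57.0 kJ mol⁻¹)
    intermediate C → product (k = 4.20 × 10⁻⁶ s⁻¹, Ea = 92.0 kJ mol⁻¹)
    (constants at −10 °C)

**Delay, not loss.** The main reason for the gap between the flasks is the difference in temperature programme: without that difference, spring ends at 95.0%, not 77.0%. Midnight ends with 1.88% quenched substrate, within the allowance of 2.00%. The excess was late rather than lost: without the passing of intermediate C into product, midnight ends at 86.0%, not 93.6%, and that step is one part of the recovery.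

**Next flask.** Take midnight with 1.6 mM protic impurity. The allowance becomes 8.00%, which is 6 percentage points higher, so you expect about 87.6% product. The computed flask gives 88.3%, with 7.35% quenched substrate.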